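**Retrosynthetic overview**

1. The target is [5,7-dihydroxy-2,2-dimethyl-8-prenyl-2H-chromen-6-yl](3-hydroxyphenyl)methanone. Ring A (phloroglucinol) and ring B (3-hydroxyphenyl) are bought; the pyran ring C is the only ring made, in the penultimate step.
2. Key disconnection: O1–C2 of ring C (oxa-6π closure of a vinyl ortho-quinone methide) together with C4–C4a, both traced back to an aryl 1,1-dimethylpropargyl ether on the ring-A oxygen para to the ketone (Claisen cascade).
3. Enabling feature: the pyran oxygen O1 (on C8a, para to C6) is the one ring-A oxygen that does not flank the aroyl group, and C4a beside it is the only ring-A carbon still bearing hydrogen once the prenyl group sits on C8. With the C5 and C7 oxygens capped as acetates, the C5 unit can travel only from this oxygen to C4a and close back onto the same oxygen.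
4. Further disconnections: propargyl ether C–O (copper-catalysed etherification), C8–prenyl (C-alkylation of the symmetric acylphloroglucinol), aryl–C(=O) (Houben–Hoesch acylation of phloroglucinol with 3-hydroxybenzonitrile).
5. Locants: chromene numbering for the product; before annulation ring A is numbered as a benzophenone (C1 bears the aroyl group, O4 is para to it, C3 bears the prenyl group, C5 is free).

Key step: step 5

Assumption: the ring-B phenol is carried unprotected through steps 2 and 3, because one equivalent of DBU (1,8-diazabicyclo[5.4.0]undec-7-ene) should ionise only the far more acidic ring-A 4-OH (para to the carbonyl).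

**Route**

Step 1
Reactants: 1 phloroglucinol (benzene-1,3,5-triol); 2 3-hydroxybenzonitrile
Product: 4 tetrahydroxybenzophenone (3-hydroxyphenyl)(2,4,6-trihydroxyphenyl)methanone, via ketiminium chloride 3 (not isolated)
Conditions: ZnCl2, HCl (g), Et2O, 0 °C; then H2O, 100 °C
Reagents that add atoms: water, O
Why: Houben–Hoesch acylation, in which the HCl/ZnCl2-activated nitrile should attack the highly nucleophilic, threefold-symmetric phloroglucinol once at carbon (the ketiminium salt deactivates the ring) and hydrolysis of the ketiminium chloride should give the ketone, the cyanophenol ring being too electron-poor to compete as nucleophile.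

Step 2
Reactants: 4 tetrahydroxybenzophenone; 5 prenyl bromide (1-bromo-3-methylbut-2-ene)
Product: 6 (3-hydroxyphenyl)[2,4,6-trihydroxy-3-(3-methylbut-2-en-1-yl)phenyl]methanone
Conditions: DBU (1.05 equiv), 5 (0.95 equiv), THF, 0 °C to rt
Reagents that add atoms: none
Why: C-alkylation of an acylphloroglucinol (vinylogous acid) anion, in which the delocalised ring-A anion should react with the soft allylic bromide at carbon (C3 and C5 are equivalent by symmetry) while the un-ionised ring-B phenol stays out and the slight deficit of bromide limits a second alkylation.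

Step 3
Reactants: 6 prenylated tetrahydroxybenzophenone; 7 3-chloro-3-methylbut-1-yne
Product: 8 [2,6-dihydroxy-3-(3-methylbut-2-en-1-yl)-4-(2-methylbut-3-yn-2-yloxy)phenyl](3-hydroxyphenyl)methanone
Conditions: CuCl2·2H2O (1 mol%), DBU (1.2 equiv), MeCN, 0 °C
Reagents that add atoms: none
Why: Copper-catalysed propargylic etherification (copper acetylide/allenylidene intermediate), in which the phenoxide of the most acidic, non-chelated hydroxyl O4 should attack through oxygen because the tertiary electrophile is hard and hindered, leaving the chelated 2- and 6-OH and the un-ionised ring-B phenol free.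

Step 4
Reactants: 8 aryl 1,1-dimethylpropargyl ether
Product: 9 3-[2,6-diacetoxy-3-(3-methylbut-2-en-1-yl)-4-(2-methylbut-3-yn-2-yloxy)benzoyl]phenyl acetate
Conditions: Ac2O, pyridine, 4-(dimethylamino)pyridine (cat.), CH2Cl2, 0 °C to rt
Reagents that add atoms: acetic anhydride, CC(=O)OC(C)=O
Why: Nucleophile-catalysed exhaustive O-acetylation of the three remaining phenols, which should remove every hydroxyl other than the future O4–H from the neighbourhood of the carbon that will carry the quinone methide.

Step 5
Reactants: 9 triacetylated aryl 1,1-dimethylpropargyl ether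
Product: 13 3-[5,7-diacetoxy-2,2-dimethyl-8-(3-methylbut-2-en-1-yl)-2H-chromene-6-carbonyl]phenyl acetate, via allenyl dienone 10 (not isolated), via allenyl phenol 11 (not isolated), via ortho-quinone methide 12 (not isolated)
Conditions: o-xylene (0.05 M, degassed), 145 °C, Ar
Reagents that add atoms: none
Why: Heating should trigger an aromatic propargyl Claisen [3,3] shift from O4 to the free ortho carbon C5 (allenyl dienone 10), re-aromatisation to allenyl phenol 11, a [1,5]-hydrogen shift from O4–H to the central allene carbon that unveils the (Z)-vinyl ortho-quinone methide 12, and an oxa-6π electrocyclisation in which the quinone methide oxygen attacks the dimethyl-substituted terminus and forms the O1–C2 bond. The closest known reaction type is the thermal rearrangement of aryl 1,1-dimethylpropargyl ethers to 2,2-dimethyl-2H-chromenes. Ring C closes by a thermally allowed disrotatory 6π electrocyclisation of the 1-oxatriene, the C4–C4a bond next to it having been made by the sigmatropic shift in the same operation. No stereocentre is created because C2 carries two methyl groups, and the C3=C4 double bond is cis by ring constraint. The step needs site selectivity at carbon (C5, not C3) and at oxygen (O4, not O6): a shift to the prenyl-bearing C3 gives a dienone that cannot enolise and should revert, whereas the acetates on O2 and O6 leave O4–H as the only hydroxyl that can hand over hydrogen and become the quinone methide oxygen, so closure is possible only onto O4. The geminal methyl groups accelerate both the sigmatropic shift and the ring closure, and re-aromatisation of ring A drives the sequence.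

Step 6
Reactants: 13 chromene triacetate
Product: 14 [5,7-dihydroxy-2,2-dimethyl-8-(3-methylbut-2-en-1-yl)-2H-chromen-6-yl](3-hydroxyphenyl)methanone (target)
Conditions: pyrrolidine (6 equiv), THF, 0 °C to rt, Ar; then aq. citric acid
Reagents that add atoms: none
Why: Aminolysis of aryl acetates, which as esters of acidic phenols should be cleaved by a secondary amine at room temperature while the chromene, the prenyl group and the hindered diaryl ketone are inert.

**Compound list**

1 | phloroglucinol (benzene-1,3,5-triol) | Oc1cc(O)cc(O)c1 | starting material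
2 | 3-hydroxybenzonitrile | N#Cc1cccc(O)c1 | starting material
3 | (3-hydroxyphenyl)(2,4,6-trihydroxyphenyl)methaniminium chloride (ketiminium chloride, not isolated) | [NH2+]=C(c1cccc(O)c1)c1c(O)cc(O)cc1O.[Cl-] | intermediate
4 | (3-hydroxyphenyl)(2,4,6-trihydroxyphenyl)methanone | O=C(c1cccc(O)c1)c1c(O)cc(O)cc1O | intermediate
5 | prenyl bromide (1-bromo-3-methylbut-2-ene) | CC(C)=CCBr | starting material
6 | (3-hydroxyphenyl)[2,4,6-trihydroxy-3-(3-methylbut-2-en-1-yl)phenyl]methanone | CC(C)=CCc1c(O)cc(O)c(C(=O)c2cccc(O)c2)c1O | intermediate
7 | 3-chloro-3-methylbut-1-yne | CC(C)(Cl)C#C | starting material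
8 | [2,6-dihydroxy-3-(3-methylbut-2-en-1-yl)-4-(2-methylbut-3-yn-2-yloxy)phenyl](3-hydroxyphenyl)methanone | CC(C)=CCc1c(OC(C)(C)C#C)cc(O)c(C(=O)c2cccc(O)c2)c1O | intermediate
9 | 3-[2,6-diacetoxy-3-(3-methylbut-2-en-1-yl)-4-(2-methylbut-3-yn-2-yloxy)benzoyl]phenyl acetate | CC(C)=CCc1c(OC(C)(C)C#C)cc(OC(C)=O)c(C(=O)c2cccc(OC(C)=O)c2)c1OC(C)=O | intermediate
10 | allenyl dienone: 3,5-diacetoxy-4-(3-acetoxybenzoyl)-6-(3-methylbuta-1,2-dien-1-yl)-2-(3-methylbut-2-en-1-yl)cyclohexa-2,4-dien-1-one (racemic at C6, not isolated) | CC(C)=CCC1=C(OC(C)=O)C(C(=O)c2cccc(OC(C)=O)c2)=C(OC(C)=O)C(C=C=C(C)C)C1=O | intermediate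
11 | allenyl phenol: 3-[2,6-diacetoxy-4-hydroxy-5-(3-methylbuta-1,2-dien-1-yl)-3-(3-methylbut-2-en-1-yl)benzoyl]phenyl acetate (not isolated) | CC(C)=CCc1c(O)c(C=C=C(C)C)c(OC(C)=O)c(C(=O)c2cccc(OC(C)=O)c2)c1OC(C)=O | intermediate
12 | ortho-quinone methide: (Z)-3,5-diacetoxy-4-(3-acetoxybenzoyl)-6-(3-methylbut-2-en-1-ylidene)-2-(3-methylbut-2-en-1-yl)cyclohexa-2,4-dien-1-one (not isolated) | CC(C)=CCC1=C(OC(C)=O)C(C(=O)c2cccc(OC(C)=O)c2)=C(OC(C)=O)/C(=C/C=C(C)C)C1=O | intermediate
13 | 3-[5,7-diacetoxy-2,2-dimethyl-8-(3-methylbut-2-en-1-yl)-2H-chromene-6-carbonyl]phenyl acetate | CC(C)=CCc1c(OC(C)=O)c(C(=O)c2cccc(OC(C)=O)c2)c(OC(C)=O)c2c1OC(C)(C)C=C2 | intermediate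
14 | [5,7-dihydroxy-2,2-dimethyl-8-(3-methylbut-2-en-1-yl)-2H-chromen-6-yl](3-hydroxyphenyl)methanone (CNP0424359.0, achiral) | CC(C)=CCc1c(O)c(C(=O)c2cccc(O)c2)c(O)c2c1OC(C)(C)C=C2 | target

**Step count and risks**

Total step count: 6. Longest linear sequence: 6 steps (from phloroglucinol).

Steps most likely to fail:

Step 5. The sigmatropic shift may go to the prenyl-bearing ortho carbon, and the resulting non-enolisable allenyl dienone may be drained by intramolecular cycloaddition or further shifts instead of reverting; prolonged heating may also scramble acetyl groups. The fallback sets out from 6 and comes back at 14, replacing the intramolecular delivery by an intermolecular formal [3+3] annulation. 6 would be condensed with 3-methylbut-2-enal under ethylenediammonium diacetate catalysis (toluene, reflux). Knoevenagel-type condensation at the only free ring-A carbon should give the unprotected vinyl ortho-quinone methide F1, which closes by the same oxa-6π electrocyclisation to 14 without protecting groups. Because the 6-hydroxyl is free in this variant, closure through it to the 8-aroyl-6-prenyl regioisomer F2 would be expected to compete, and F2 would be removed by chromatography.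

Step 3. The ambident ring-A anion may be alkylated at carbon C5, the ring-B phenol may be alkylated, or the etherification may stall beside the prenyl group. The fallback sets out from 6 and comes back at 9, protecting first and alkylating a single phenol afterwards. 6 would be peracetylated (Ac2O, pyridine, 4-(dimethylamino)pyridine) to the tetraacetate F3. The 4-O-acetyl group, the ester of the most acidic phenol (para to the ketone), would be removed selectively with thiophenol and imidazole in N-methyl-2-pyrrolidone to give the 4-hydroxy triacetate F4. Its single, non-ambident phenoxide would then be etherified with 7 (CuCl2·2H2O cat., DBU, MeCN, 0 °C) to give 9, which makes step 4 unnecessary.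

Step 2. Over-alkylation to 3,5-diprenyl and dearomatised geminal diprenyl products, and O-prenylation, may erode the mono-C-prenyl compound. The fallback sets out from 4 and comes back at 6, delivering the prenyl group from oxygen by a sigmatropic shift. 4 would be etherified at O4 with 7 (CuCl2·2H2O cat., DBU, MeCN, 0 °C) to the 1,1-dimethylpropargyl ether F5. Semi-hydrogenation (H2, Pd/CaCO3 poisoned with Pb(OAc)2, quinoline, EtOAc) would give the 1,1-dimethylallyl ether F6. Heating (toluene, 110 °C) should bring about an aromatic Claisen rearrangement that transfers exactly one prenyl group, with allyl inversion, to the ortho carbon (C3 and C5 are equivalent) and give 6.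

**Further compounds**

F1 | step 5 | (Z)-3,5-dihydroxy-4-(3-hydroxybenzoyl)-6-(3-methylbut-2-en-1-ylidene)-2-(3-methylbut-2-en-1-yl)cyclohexa-2,4-dien-1-one (unprotected vinyl ortho-quinone methide, not isolated) | CC(C)=CCC1=C(O)C(C(=O)c2cccc(O)c2)=C(O)/C(=C/C=C(C)C)C1=O
F2 | step 5 | [5,7-dihydroxy-2,2-dimethyl-6-(3-methylbut-2-en-1-yl)-2H-chromen-8-yl](3-hydroxyphenyl)methanone (regioisomer) | CC(C)=CCc1c(O)c2C=CC(C)(C)Oc2c(C(=O)c2cccc(O)c2)c1O
F3 | step 3 | 3-[2,4,6-triacetoxy-3-(3-methylbut-2-en-1-yl)benzoyl]phenyl acetate | CC(C)=CCc1c(OC(C)=O)cc(OC(C)=O)c(C(=O)c2cccc(OC(C)=O)c2)c1OC(C)=O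
F4 | step 3 | 3-[2,6-diacetoxy-4-hydroxy-3-(3-methylbut-2-en-1-yl)benzoyl]phenyl acetate | CC(C)=CCc1c(O)cc(OC(C)=O)c(C(=O)c2cccc(OC(C)=O)c2)c1OC(C)=O
F5 | step 2 | [2,6-dihydroxy-4-(2-methylbut-3-yn-2-yloxy)phenyl](3-hydroxyphenyl)methanone | CC(C)(C#C)Oc1cc(O)c(C(=O)c2cccc(O)c2)c(O)c1
F6 | step 2 | [2,6-dihydroxy-4-(2-methylbut-3-en-2-yloxy)phenyl](3-hydroxyphenyl)methanone | CC(C)(C=C)Oc1cc(O)c(C(=O)c2cccc(O)c2)c(O)c1
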